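## Structural features

The target is a flavonol: a benzene ring A fused to a 4-pyranone ring C, with ring B, a 4-hydroxyphenyl group, attached at C2 by one single bond. There is no stereocentre. Ring A is substituted on five contiguous carbons: the C4 carbonyl carbon at C4a, hydroxyl at C5, methoxy at C7, acetoxy at C8 and the ring oxygen O1 at C8a; only C6 bears hydrogen. Ring C holds the C4 ketone between the chelated 5-OH and an enolic 3-OH. The fragile group is the aryl acetate on O8: amines, alkoxides and aqueous base cleave it, so it must be introduced late and every later step must be neutral or weakly acidic. The unmasked polyphenol is also sensitive to oxidants. The real difficulty is therefore placement and differentiation: only O8 may be acylated among four hydroxyl oxygens (O3, O5, O8, O4'), and the carbon substituent must be placed at C4a, between O5 and O1, although C6 is also open. The key step exploits the fact that C4 is a carbonyl carbon bonded only to C4a and C3. It can therefore be delivered as carbon monoxide between the C4a–I bond of a ring A ortho-iodophenol, whose hydroxyl becomes O1, and a terminal arylalkyne that supplies C3, C2 and ring B.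

## Logic of the disconnections

22 to 21. The two benzylic O–CH2 bonds on O5 and O4' are cut last. Hydrogenolysis is neutral and free of nucleophiles, which the O8 ester requires, and it frees both phenols in one operation. The forward step must spare the ester and the C2=C3 bond, so alcohol solvents and bases are excluded.

21 to 19. The C3–O bond is cut, because an alkyne-derived flavone carries hydrogen at C3. Oxidising after the ester is in place means a free C3 hydroxyl never coexists with a free O8 hydroxyl, so O3 needs no protecting group and one step is saved. The forward oxidant must be neutral, must prefer the C2=C3 bond to benzylic C–H bonds and must meet no free phenol; the reaction passes through 20, whose two stereocentres are lost again.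

19 to 18. The O8–C(acyl) bond is cut. In 18 the oxygen on C8 is the only one bearing hydrogen, so acylation is unambiguous. The forward step needs a nucleophilic catalyst because this hydroxyl sits between the methoxy group and O1.

18 to 17. The O8–CH2 bond of the acetal is cut. An acetal lets O8 pass through hot secondary amine, hydroxide and organolithium reagents and still be freed alone. The forward step needs acid mild enough to keep the benzyl ether on O5, which is peri to the carbonyl.

17 to 12, 13 and 14. C4a–C4, C4–C3 and O1–C2 are cut together, which removes ring C and the whole bridge between ring A and ring B. What remains is a fully oxygenated benzene, a gas and a purchasable alkyne. The forward step must insert 14 before the alkyne couples, must close 6-endo, and needs the hydroxyl beside iodine free while O5 and O8 stay capped.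

12 to 11. The O–C(carbamoyl) bond is cut. The carbamate only served to steer iodine and is removed just before the phenol is needed. The forward hydrolysis must reach a carbonyl screened by iodine and by the acetal without harming either.

11 to 9. The C4a–I bond is cut. In a free phenol C4a and C6 are each activated by three oxygens, so electrophilic iodination cannot be trusted. A carbamate on the C8a oxygen has only one open ortho position, C4a, and the O5 ether reinforces metalation there (through 10). Lithiation must beat benzylic deprotonation, and the iodine quench must precede carbamoyl migration.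

9 to 8. The O–C(carbamoyl) bond is cut to the free phenol. This costs one simple step and demands only complete O-acylation of a hindered phenoxide.

8 to 5. The C8a–O bond is replaced by C8a–Br. Bromine is the placeholder that the starting material already carries at this carbon, and exchange through 6 and 7 keeps the position fixed. Halogen–lithium exchange at low temperature must be faster than any reaction at the benzyl ether.

5 to 4. The O5–CH2Ph bond is cut. Benzyl is chosen because it lasts through acid, base and organolithium steps and leaves only in the final hydrogenolysis. The forward alkylation is undemanding.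

4 to 2. The C5–O bond is cut back to a C5–CHO bond (through 3). Aryl migration to a peracid oxygen turns a 3,4,5-trisubstituted benzaldehyde into the 1,2,3,5-tetraoxygenated pattern of ring A. Aryl, not hydride, must migrate, and the acetal must survive the peracid.

2 to 1. The O8–CH2OMe bond is cut. Capping the only hydroxyl of 1 first keeps it out of the oxidation and of all organometallic steps. The forward step asks only for a hindered-amine base.

## Other disconnections considered

Alternative 1: The cut runs through C3–C4 and O1–C2. Ring C would be closed by joining a ring A acyl donor, 2-(acetyloxy)-3-(allyloxy)-6-(benzyloxy)-4-methoxybenzoyl chloride A2, to an enamine that already carries the C3 oxygen and ring B, 4-{(Z)-2-(benzyloxy)-1-[4-(benzyloxy)phenyl]ethenyl}morpholine A3 (its geometry is not critical). In the forward step A3 would be C-acylated at its β-carbon by A2; after loss of the acetyl group the phenoxide would add to C2 and expel the amine, giving 8-(allyloxy)-3,5-bis(benzyloxy)-2-[4-(benzyloxy)phenyl]-7-methoxy-4H-chromen-4-one A1.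
- In its favour: the C3 oxygen arrives with A3, so no late oxidation of C3 is needed, which is better than the chosen plan. No pressure vessel or transition metal is required for ring closure, also better.
- Against it: A2 has both ortho positions occupied and is a hindered acylating agent. A3 is an electron-rich, hydrolytically sensitive enamine that could be acylated on carbon or lose the amine prematurely. Making A2 still requires a carbon substituent at C4a, which is the same ortho-functionalisation problem, followed by O-acetylation and acid chloride formation. The allyl group on O8 would need a palladium-mediated removal before acetylation.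
- Comparison: structurally both plans join a ring A piece to a ring B piece and are equally convergent. Mechanistically this one is polar and forms two bonds where the chosen step forms three. After the key step it should need three steps (deallylation, acetylation, hydrogenolysis) against four, so it is better there. Before the key step it should need more, so the overall length is estimated as equal or slightly longer.

Alternative 2: The cut is at C4a–C5 together with the rest of ring A, which would be grown onto a preformed pyranone. 3-(Benzyloxy)-2-[4-(benzyloxy)phenyl]-4H-pyran-4-one A7, metalated at C6, would add to the ketone-like carbonyl of 3-methoxycyclobut-3-ene-1,2-dione A6 to give rac-4-{5-(benzyloxy)-6-[4-(benzyloxy)phenyl]-4-oxo-4H-pyran-2-yl}-4-hydroxy-3-methoxycyclobut-2-en-1-one A5. Heating A5 would open the four-membered ring (4π) to a dienylketene, whose ketene carbon closes (6π) onto the pyranone carbon that becomes C4a. Tautomerisation would give 3-(benzyloxy)-2-[4-(benzyloxy)phenyl]-5,8-dihydroxy-7-methoxy-4H-chromen-4-one A4.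
- In its favour: the oxygen pattern of ring A is fixed by construction, with no aromatic substitution to direct and no protecting groups on ring A, which is better than the chosen plan. In A4 the 5-OH is chelated and the 8-OH is not, so direct 8-O-acetylation and hydrogenolysis could finish the synthesis in two steps, which is shorter.
- Against it: ring C and ring B must already exist in A7, so the flavonol-type pyranone still has to be made by other chemistry. Metalation of A7 next to the ring oxygen competes with attack on its carbonyl. The electrocyclisation would use a double bond of a cross-conjugated pyranone, which is less well supported than closure onto a benzene or alkene. A4 is a 5,8-hydroquinone that should oxidise readily to the quinone, and mono-acetylation rests on hydrogen bonding alone.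
- Comparison: it is the more elegant answer to ring A, and the equal of the chosen plan in having no stereochemical issue. Its risk is concentrated in steps that are less precedented. Counting the preparation of A7 and A6, its length is estimated as comparable or longer.

Alternative 3: The cut is at C4–C4a. (2E)-3-[2,5-Bis(allyloxy)-3-methoxyphenoxy]-2-(benzyloxy)-3-[4-(benzyloxy)phenyl]prop-2-enoic acid A9 would be activated (mixed trifluoroacetic anhydride, or acid chloride and SnCl4) and would acylate the free ortho carbon of its aryloxy ring, giving 5,8-bis(allyloxy)-3-(benzyloxy)-2-[4-(benzyloxy)phenyl]-7-methoxy-4H-chromen-4-one A8.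
- In its favour: the other ortho position is blocked, so the closure can only occur at C4a, which is equal to the chosen plan in regiocontrol. Ring A enters as a simple phenol ether with no halogen, which is better. The C3 oxygen is already present, which is better.
- Against it: A9 is a tetrasubstituted push–pull alkene whose carboxyl must be cis to the aryloxy group, and making it by addition–elimination of a hindered phenol is itself demanding. Friedel–Crafts conditions threaten the allyl ethers and the benzyl enol ether. After A8 both allyl groups fall together, so the endgame again relies on selective acetylation of the 8-OH beside the chelated 5-OH.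
- Comparison: mechanistically it is a classical electrophilic closure forming one bond against three. The endgame would be three steps against four, which is better. The preparation of A9 is estimated to cost what the iodophenol costs, so step economy is about equal and the reliability of the central step is lower.

Key step: step 8

## Route

Remarks on the chemistry:
- Mapped atom by atom onto the target, iodophenol 12 and flavone 17 need no structural correction: iodine sits on C4a, benzyl on O5, methyl on O7, methoxymethyl on O8, and the free hydroxyl becomes O1.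
- Because the amine of the key step would cleave an aryl acetate, O8 carries the acetal through step 8. The acetate is put on before C3 is oxidised, so O3 never needs a protecting group and four steps follow the key step.
- With the para oxygen of aldehyde 2 capped, the aldehyde-to-phenol change is run as a peracid Baeyer–Villiger oxidation, not with alkaline peroxide.
- Alkyne 13 is assumed to be purchased.
- Epoxide 20 is racemic, which is without consequence because both stereocentres disappear in the same step.

Step 1
Reactants: 1 5-bromovanillin (3-bromo-4-hydroxy-5-methoxybenzaldehyde)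
Product: 2 3-bromo-5-methoxy-4-(methoxymethoxy)benzaldehyde
Conditions: MOMCl, i-Pr2NEt, CH2Cl2, 0 °C → rt
Reagents that add atoms: chloromethyl methyl ether COCCl
Why: O-Alkylation of the acidic phenol with an α-chloro ether gives the mixed acetal; it masks the future O8 against base, peracid and organolithium reagents and can later be removed with dilute acid while benzyl ethers stay.

Step 2
Reactants: 2 3-bromo-5-methoxy-4-(methoxymethoxy)benzaldehyde
Product: 4 3-bromo-5-methoxy-4-(methoxymethoxy)phenol, via aryl formate 3 (not isolated)
Conditions: mCPBA, CH2Cl2, 0 °C → rt; then K2CO3 (cat.), MeOH, rt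
Reagents that add atoms: 3-chloroperoxybenzoic acid OOC(=O)c1cccc(Cl)c1
Why: Baeyer–Villiger (Dakin-type) oxidation: in the peracid adduct the oxygen-rich aryl group should migrate in preference to hydride to give formate 3, which is transesterified by methanol to the phenol; this converts the aldehyde carbon position into the future O5.

Step 3
Reactants: 4 3-bromo-5-methoxy-4-(methoxymethoxy)phenol
Product: 5 5-(benzyloxy)-1-bromo-3-methoxy-2-(methoxymethoxy)benzene
Conditions: BnBr, K2CO3, DMF, rt
Reagents that add atoms: benzyl bromide BrCc1ccccc1
Why: Williamson ether synthesis on the unhindered phenoxide; benzyl is chosen for O5 because it should survive acid, base and cold organolithium reagents and leave only in the final hydrogenolysis.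

Step 4
Reactants: 5 5-(benzyloxy)-1-bromo-3-methoxy-2-(methoxymethoxy)benzene
Product: 8 5-(benzyloxy)-3-methoxy-2-(methoxymethoxy)phenol, via aryllithium 6 (not isolated), via lithium aryltrimethoxyborate 7 (not isolated)
Conditions: n-BuLi, THF, −78 °C; B(OMe)3, −78 → 0 °C; then 30% aq H2O2, 0 °C → rt
Reagents that add atoms: hydrogen peroxide OO (the phenol oxygen); n-butyllithium [Li]CCCC (lithium, held only in 6 and 7); trimethyl borate COB(OC)OC (held only in 7)
Why: Bromine–lithium exchange, assisted by the ortho acetal oxygen, gives 6, which is trapped as borate 7; peroxide oxidation proceeds by 1,2-migration of the aryl group from boron to oxygen at the same ring carbon, so the hydroxyl appears exactly where bromine was (the future O1).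

Step 5
Reactants: 8 5-(benzyloxy)-3-methoxy-2-(methoxymethoxy)phenol
Product: 9 5-(benzyloxy)-3-methoxy-2-(methoxymethoxy)phenyl diethylcarbamate
Conditions: NaH, ClCONEt2, THF, 0 °C → rt
Reagents that add atoms: diethylcarbamoyl chloride CCN(CC)C(Cl)=O
Why: O-Carbamoylation of the sodium phenoxide; the diethylcarbamate removes the acidic proton and is the strongest oxygen-based directing group for ortho-lithiation.

Step 6
Reactants: 9 5-(benzyloxy)-3-methoxy-2-(methoxymethoxy)phenyl diethylcarbamate
Product: 11 3-(benzyloxy)-2-iodo-5-methoxy-6-(methoxymethoxy)phenyl diethylcarbamate, via ortho-lithiated carbamate 10 (not isolated)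
Conditions: s-BuLi, TMEDA, THF, −78 °C; then I2, THF, −78 °C → rt
Reagents that add atoms: iodine II; sec-butyllithium [Li]C(C)CC (lithium, held only in 10)
Why: Directed ortho-metalation: the carbamate can direct only to C4a because its other ortho carbon bears the acetal oxygen, and the benzyloxy group on the far side reinforces lithiation at the same carbon; quenching with iodine at −78 °C should precede any anionic ortho-Fries migration.

Step 7
Reactants: 11 3-(benzyloxy)-2-iodo-5-methoxy-6-(methoxymethoxy)phenyl diethylcarbamate
Product: 12 3-(benzyloxy)-2-iodo-5-methoxy-6-(methoxymethoxy)phenol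
Conditions: NaOH, EtOH–H2O, reflux
Reagents that add atoms: none
Why: Base hydrolysis of the aryl carbamate by addition–elimination at the carbonyl releases the phenoxide; aryl iodide, benzyl ether and acetal are inert to hydroxide, and a buffered work-up keeps the acetal.

Step 8
Reactants: 12 3-(benzyloxy)-2-iodo-5-methoxy-6-(methoxymethoxy)phenol; 13 1-(benzyloxy)-4-ethynylbenzene; 14 carbon monoxide
Product: 17 5-(benzyloxy)-2-[4-(benzyloxy)phenyl]-7-methoxy-8-(methoxymethoxy)-4H-chromen-4-one, via ortho-hydroxyaryl ynone 15 (not isolated), via diethylamino enone 16 (not isolated)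
Conditions: PdCl2(PPh3)2 (5 mol %), 13 (1.5 equiv), Et2NH, CO (20 bar), 120 °C, autoclave
Reagents that add atoms: diethylamine CCNCC (its nitrogen and ethyl groups are held only in 16 and are released again)
Why: PdCl2(PPh3)2 is reduced in the amine/CO medium to zerovalent palladium, which inserts into the C4a–I bond of 12; 14 then inserts to give an aroyl complex of divalent palladium. The terminal alkyne 13, deprotonated by Et2NH, is transferred to palladium and reductive elimination gives ynone 15, forming C4a–C4 and C4–C3. Et2NH adds to 15 to give enaminone 16, and the neighbouring phenoxide attacks C2 and expels the amine, forming O1–C2 and ring C. The closest known reaction type is the palladium-catalysed carbonylative annulation of 2-iodophenols with terminal alkynes (carbonylative Sonogashira coupling followed by heterocyclisation). Ring C closes in the 6-endo mode (6-endo-dig with respect to the ynone, carried out as an addition–elimination on 16). No stereocentre is formed. CO insertion before alkyne transfer should be secured by the copper-free conditions, the CO pressure and the fast migration of the electron-rich, doubly ortho-substituted aryl group onto CO. The 6-endo closure over the 5-exo closure to an aurone should be secured by the secondary amine, which makes C2 of 16 the only electrophilic carbon within reach of the phenoxide.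

Step 9
Reactants: 17 5-(benzyloxy)-2-[4-(benzyloxy)phenyl]-7-methoxy-8-(methoxymethoxy)-4H-chromen-4-one
Product: 18 5-(benzyloxy)-2-[4-(benzyloxy)phenyl]-8-hydroxy-7-methoxy-4H-chromen-4-one
Conditions: HCl (2 M), MeOH–THF, 40 °C
Reagents that add atoms: none
Why: Acid-catalysed acetal exchange with methanol removes the methoxymethyl group; aryl benzyl ethers, including the peri ether on O5, should be stable to dilute HCl at this temperature.

Step 10
Reactants: 18 5-(benzyloxy)-2-[4-(benzyloxy)phenyl]-8-hydroxy-7-methoxy-4H-chromen-4-one
Product: 19 5-(benzyloxy)-2-[4-(benzyloxy)phenyl]-7-methoxy-4-oxo-4H-chromen-8-yl acetate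
Conditions: Ac2O, pyridine, DMAP (cat.), CH2Cl2, rt
Reagents that add atoms: acetic anhydride CC(=O)OC(C)=O
Why: Nucleophile-catalysed O-acylation of the only free hydroxyl in 18, so the acetate can only be placed on O8.

Step 11
Reactants: 19 5-(benzyloxy)-2-[4-(benzyloxy)phenyl]-7-methoxy-4-oxo-4H-chromen-8-yl acetate
Product: 21 5-(benzyloxy)-2-[4-(benzyloxy)phenyl]-3-hydroxy-7-methoxy-4-oxo-4H-chromen-8-yl acetate, via racemic 2,3-epoxide 20 (not isolated)
Conditions: DMDO (acetone), CH2Cl2, 0 °C → rt; then p-TsOH·H2O (cat.), CH2Cl2, rt
Reagents that add atoms: dimethyldioxirane CC1(C)OO1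
Why: Electrophilic epoxidation of the enol-ether-like C2=C3 bond by the neutral dioxirane gives the cis-fused epoxide 20 as a racemate (its two stereocentres are uncontrolled and need no control). Catalytic acid opens the oxirane at C2 to a cation stabilised by O1 and the aryl group, and loss of the C3 proton gives the 3-hydroxyflavone, so both stereocentres vanish; acetate and benzyl ethers should tolerate these neutral to weakly acidic conditions.

Step 12
Reactants: 21 5-(benzyloxy)-2-[4-(benzyloxy)phenyl]-3-hydroxy-7-methoxy-4-oxo-4H-chromen-8-yl acetate
Product: 22 3,5-dihydroxy-2-(4-hydroxyphenyl)-7-methoxy-4-oxo-4H-chromen-8-yl acetate (pollenitin 8-acetate)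
Conditions: H2 (1 atm), 10% Pd/C, EtOAc–THF, rt
Reagents that add atoms: none
Why: Heterogeneous hydrogenolysis of the two aryl benzyl ethers under neutral, non-nucleophilic conditions; the aryl acetate should be untouched and the conjugated, tetrasubstituted C2=C3 bond should not be reduced at atmospheric pressure.

## Compound list

1 | 5-bromovanillin | COc1cc(C=O)cc(Br)c1O | starting material
2 | 3-bromo-5-methoxy-4-(methoxymethoxy)benzaldehyde | COCOc1c(Br)cc(C=O)cc1OC | intermediate
3 | 3-bromo-5-methoxy-4-(methoxymethoxy)phenyl formate (formed in the flask) | COCOc1c(Br)cc(OC=O)cc1OC | intermediate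
4 | 3-bromo-5-methoxy-4-(methoxymethoxy)phenol | COCOc1c(Br)cc(O)cc1OC | intermediate
5 | 5-(benzyloxy)-1-bromo-3-methoxy-2-(methoxymethoxy)benzene | COCOc1c(Br)cc(OCc2ccccc2)cc1OC | intermediate
6 | [5-(benzyloxy)-3-methoxy-2-(methoxymethoxy)phenyl]lithium (formed in the flask) | [Li]c1cc(OCc2ccccc2)cc(OC)c1OCOC | intermediate
7 | lithium [5-(benzyloxy)-3-methoxy-2-(methoxymethoxy)phenyl]trimethoxyborate (formed in the flask) | [Li+].CO[B-](OC)(OC)c1cc(OCc2ccccc2)cc(OC)c1OCOC | intermediate
8 | 5-(benzyloxy)-3-methoxy-2-(methoxymethoxy)phenol | COCOc1c(O)cc(OCc2ccccc2)cc1OC | intermediate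
9 | 5-(benzyloxy)-3-methoxy-2-(methoxymethoxy)phenyl diethylcarbamate | CCN(CC)C(=O)Oc1cc(OCc2ccccc2)cc(OC)c1OCOC | intermediate
10 | {6-(benzyloxy)-2-[(diethylcarbamoyl)oxy]-4-methoxy-3-(methoxymethoxy)phenyl}lithium (formed in the flask) | [Li]c1c(OCc2ccccc2)cc(OC)c(OCOC)c1OC(=O)N(CC)CC | intermediate
11 | 3-(benzyloxy)-2-iodo-5-methoxy-6-(methoxymethoxy)phenyl diethylcarbamate | CCN(CC)C(=O)Oc1c(I)c(OCc2ccccc2)cc(OC)c1OCOC | intermediate
12 | 3-(benzyloxy)-2-iodo-5-methoxy-6-(methoxymethoxy)phenol | COCOc1c(O)c(I)c(OCc2ccccc2)cc1OC | intermediate
13 | 1-(benzyloxy)-4-ethynylbenzene | C#Cc1ccc(OCc2ccccc2)cc1 | starting material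
14 | carbon monoxide | [C-]#[O+] | starting material
15 | 1-[6-(benzyloxy)-2-hydroxy-4-methoxy-3-(methoxymethoxy)phenyl]-3-[4-(benzyloxy)phenyl]prop-2-yn-1-one (formed in the flask) | COCOc1c(OC)cc(OCc2ccccc2)c(C(=O)C#Cc2ccc(OCc3ccccc3)cc2)c1O | intermediate
16 | (2E)-1-[6-(benzyloxy)-2-hydroxy-4-methoxy-3-(methoxymethoxy)phenyl]-3-[4-(benzyloxy)phenyl]-3-(diethylamino)prop-2-en-1-one (formed in the flask) | COCOc1c(OC)cc(OCc2ccccc2)c(C(=O)/C=C(/N(CC)CC)c2ccc(OCc3ccccc3)cc2)c1O | intermediate
17 | 5-(benzyloxy)-2-[4-(benzyloxy)phenyl]-7-methoxy-8-(methoxymethoxy)-4H-chromen-4-one | COCOc1c(OC)cc(OCc2ccccc2)c2c(=O)cc(-c3ccc(OCc4ccccc4)cc3)oc12 | intermediate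
18 | 5-(benzyloxy)-2-[4-(benzyloxy)phenyl]-8-hydroxy-7-methoxy-4H-chromen-4-one | COc1cc(OCc2ccccc2)c2c(=O)cc(-c3ccc(OCc4ccccc4)cc3)oc2c1O | intermediate
19 | 5-(benzyloxy)-2-[4-(benzyloxy)phenyl]-7-methoxy-4-oxo-4H-chromen-8-yl acetate | COc1cc(OCc2ccccc2)c2c(=O)cc(-c3ccc(OCc4ccccc4)cc3)oc2c1OC(C)=O | intermediate
20 | rac-5-(benzyloxy)-2-[4-(benzyloxy)phenyl]-2,3-epoxy-7-methoxy-4-oxo-3,4-dihydro-2H-chromen-8-yl acetate (oxirane cis-fused across C2–C3; racemic, one enantiomer drawn; formed in the flask) | COc1cc(OCc2ccccc2)c2C(=O)[C@@H]3O[C@]3(c4ccc(OCc5ccccc5)cc4)Oc2c1OC(C)=O | intermediate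
21 | 5-(benzyloxy)-2-[4-(benzyloxy)phenyl]-3-hydroxy-7-methoxy-4-oxo-4H-chromen-8-yl acetate | COc1cc(OCc2ccccc2)c2c(=O)c(O)c(-c3ccc(OCc4ccccc4)cc3)oc2c1OC(C)=O | intermediate
22 | 3,5-dihydroxy-2-(4-hydroxyphenyl)-7-methoxy-4-oxo-4H-chromen-8-yl acetate (pollenitin 8-acetate) | COc1cc(O)c2c(=O)c(O)c(-c3ccc(O)cc3)oc2c1OC(C)=O | target

## Step count and least certain steps

Total step count: 12. Longest linear sequence: 12 steps (1 to 22); 13 and 14 enter in step 8 as purchased materials.

Step 8 (key step). The most likely failure is consumption of the aroylpalladium intermediate by the wrong partner: capture by Et2NH, or transfer of the alkyne to arylpalladium before CO has inserted. Both become serious if oxidative addition into the C–I bond flanked by two oxygen substituents is slow and CO uptake lags; reductive loss of iodine is the third leak. The fallback sets out from 8 and comes back at 17, giving up CO as the source of C4. Magnesium-mediated ortho-formylation (MgCl2, Et3N, paraformaldehyde, MeCN, reflux) can only reach C4a, because the other ortho carbon is blocked, and would give 6-(benzyloxy)-2-hydroxy-4-methoxy-3-(methoxymethoxy)benzaldehyde F1. Alkyne 13, deprotonated with n-BuLi (2.5 equiv, THF, −78 °C), would add to F1 to give rac-3-(benzyloxy)-2-{3-[4-(benzyloxy)phenyl]-1-hydroxyprop-2-yn-1-yl}-5-methoxy-6-(methoxymethoxy)phenol F2. MnO2 in CH2Cl2 would oxidise F2 to 15, isolated in this case, and Et2NH in EtOH would close 15 to 17 through 16. Compounds 9 to 12 are bypassed.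

Step 6. The most likely failure is deprotonation at the benzylic CH2 of the O5 benzyl ether, followed by Wittig rearrangement, or migration of the carbamoyl group from oxygen to the lithiated carbon before iodine arrives. The fallback sets out from 8 and comes back at 12 without any organolithium reagent. Amine-catalysed ortho-bromination of the free phenol (NBS, i-Pr2NH cat., CH2Cl2, 0 °C), in which a hydrogen-bonded N-bromoamine delivers bromine beside the hydroxyl, would give 3-(benzyloxy)-2-bromo-5-methoxy-6-(methoxymethoxy)phenol F3. Copper-catalysed halogen exchange (CuI cat., NaI, trans-N,N'-dimethylcyclohexane-1,2-diamine, dioxane, 110 °C) would convert F3 into 12.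

Step 7. The most likely failure is incomplete hydrolysis, because the carbamate carbonyl is screened on both sides by iodine and by the acetal; forcing the reaction risks loss of iodine or of the acetal during work-up. A milder reagent for the same cleavage, Cp2Zr(H)Cl in THF at rt, would be tried first. The fallback proper replaces the carbamate by a fluoride-labile directing group; it sets out from 8 and comes back at 12. SEMCl and i-Pr2NEt in CH2Cl2 would give 5-(benzyloxy)-3-methoxy-2-(methoxymethoxy)-1-{[2-(trimethylsilyl)ethoxy]methoxy}benzene F4. Lithiation between the two ether oxygens (s-BuLi, TMEDA, THF, −78 °C) and iodine quench would give 1-(benzyloxy)-2-iodo-5-methoxy-4-(methoxymethoxy)-3-{[2-(trimethylsilyl)ethoxy]methoxy}benzene F5. Bu4NF in THF–DMPU at 60 °C would then release 12, the silicon-free methoxymethyl group staying in place.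

Step 11. The most likely failure is slow epoxidation of the conjugated C2=C3 bond, so that excess dioxirane begins to oxidise the benzylic CH2 groups of the benzyl ethers. The fallback sets out from 17, replaces steps 9 to 12 and comes back at 22, at the cost of one extra step.
- C3-Lithiation and borate oxidation (LiN(i-Pr)2, THF, −78 °C; B(OMe)3; then H2O2, AcOH) would give 5-(benzyloxy)-2-[4-(benzyloxy)phenyl]-3-hydroxy-7-methoxy-8-(methoxymethoxy)-4H-chromen-4-one F6.
- BnBr and K2CO3 in DMF would give 3,5-bis(benzyloxy)-2-[4-(benzyloxy)phenyl]-7-methoxy-8-(methoxymethoxy)-4H-chromen-4-one F7.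
- HCl in MeOH–THF would give 3,5-bis(benzyloxy)-2-[4-(benzyloxy)phenyl]-8-hydroxy-7-methoxy-4H-chromen-4-one F8.
- Ac2O and pyridine would give 3,5-bis(benzyloxy)-2-[4-(benzyloxy)phenyl]-7-methoxy-4-oxo-4H-chromen-8-yl acetate F9.
- Hydrogenolysis of F9 (H2, 10% Pd/C, EtOAc–THF) would give 22.

## Further compounds

F1 | step 8 | 6-(benzyloxy)-2-hydroxy-4-methoxy-3-(methoxymethoxy)benzaldehyde | COCOc1c(OC)cc(OCc2ccccc2)c(C=O)c1O
F2 | step 8 | rac-3-(benzyloxy)-2-{3-[4-(benzyloxy)phenyl]-1-hydroxyprop-2-yn-1-yl}-5-methoxy-6-(methoxymethoxy)phenol (racemic, one enantiomer drawn) | COCOc1c(OC)cc(OCc2ccccc2)c([C@H](O)C#Cc2ccc(OCc3ccccc3)cc2)c1O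
F3 | step 6 | 3-(benzyloxy)-2-bromo-5-methoxy-6-(methoxymethoxy)phenol | COCOc1c(O)c(Br)c(OCc2ccccc2)cc1OC
F4 | step 7 | 5-(benzyloxy)-3-methoxy-2-(methoxymethoxy)-1-{[2-(trimethylsilyl)ethoxy]methoxy}benzene | COCOc1c(OCOCC[Si](C)(C)C)cc(OCc2ccccc2)cc1OC
F5 | step 7 | 1-(benzyloxy)-2-iodo-5-methoxy-4-(methoxymethoxy)-3-{[2-(trimethylsilyl)ethoxy]methoxy}benzene | COCOc1c(OCOCC[Si](C)(C)C)c(I)c(OCc2ccccc2)cc1OC
F6 | step 11 | 5-(benzyloxy)-2-[4-(benzyloxy)phenyl]-3-hydroxy-7-methoxy-8-(methoxymethoxy)-4H-chromen-4-one | COCOc1c(OC)cc(OCc2ccccc2)c2c(=O)c(O)c(-c3ccc(OCc4ccccc4)cc3)oc12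
F7 | step 11 | 3,5-bis(benzyloxy)-2-[4-(benzyloxy)phenyl]-7-methoxy-8-(methoxymethoxy)-4H-chromen-4-one | COCOc1c(OC)cc(OCc2ccccc2)c2c(=O)c(OCc3ccccc3)c(-c3ccc(OCc4ccccc4)cc3)oc12
F8 | step 11 | 3,5-bis(benzyloxy)-2-[4-(benzyloxy)phenyl]-8-hydroxy-7-methoxy-4H-chromen-4-one | COc1cc(OCc2ccccc2)c2c(=O)c(OCc3ccccc3)c(-c3ccc(OCc4ccccc4)cc3)oc2c1O
F9 | step 11 | 3,5-bis(benzyloxy)-2-[4-(benzyloxy)phenyl]-7-methoxy-4-oxo-4H-chromen-8-yl acetate | COc1cc(OCc2ccccc2)c2c(=O)c(OCc3ccccc3)c(-c3ccc(OCc4ccccc4)cc3)oc2c1OC(C)=O
A1 | alternative 1 | 8-(allyloxy)-3,5-bis(benzyloxy)-2-[4-(benzyloxy)phenyl]-7-methoxy-4H-chromen-4-one | COc1cc(OCc2ccccc2)c2c(=O)c(OCc3ccccc3)c(-c3ccc(OCc4ccccc4)cc3)oc2c1OCC=C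
A2 | alternative 1 | 2-(acetyloxy)-3-(allyloxy)-6-(benzyloxy)-4-methoxybenzoyl chloride | CC(=O)Oc1c(OCC=C)c(OC)cc(OCc2ccccc2)c1C(Cl)=O
A3 | alternative 1 | 4-{(Z)-2-(benzyloxy)-1-[4-(benzyloxy)phenyl]ethenyl}morpholine | O(Cc1ccccc1)/C=C(\N1CCOCC1)c1ccc(OCc2ccccc2)cc1
A4 | alternative 2 | 3-(benzyloxy)-2-[4-(benzyloxy)phenyl]-5,8-dihydroxy-7-methoxy-4H-chromen-4-one | COc1cc(O)c2c(=O)c(OCc3ccccc3)c(-c3ccc(OCc4ccccc4)cc3)oc2c1O
A5 | alternative 2 | rac-4-{5-(benzyloxy)-6-[4-(benzyloxy)phenyl]-4-oxo-4H-pyran-2-yl}-4-hydroxy-3-methoxycyclobut-2-en-1-one (racemic, one enantiomer drawn) | COC1=CC(=O)[C@]1(O)c1cc(=O)c(OCc2ccccc2)c(-c2ccc(OCc3ccccc3)cc2)o1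
A6 | alternative 2 | 3-methoxycyclobut-3-ene-1,2-dione | COC1=CC(=O)C1=O
A7 | alternative 2 | 3-(benzyloxy)-2-[4-(benzyloxy)phenyl]-4H-pyran-4-one | O=c1ccoc(-c2ccc(OCc3ccccc3)cc2)c1OCc1ccccc1
A8 | alternative 3 | 5,8-bis(allyloxy)-3-(benzyloxy)-2-[4-(benzyloxy)phenyl]-7-methoxy-4H-chromen-4-one | COc1cc(OCC=C)c2c(=O)c(OCc3ccccc3)c(-c3ccc(OCc4ccccc4)cc3)oc2c1OCC=C
A9 | alternative 3 | (2E)-3-[2,5-bis(allyloxy)-3-methoxyphenoxy]-2-(benzyloxy)-3-[4-(benzyloxy)phenyl]prop-2-enoic acid | OC(=O)/C(OCc1ccccc1)=C(/c1ccc(OCc2ccccc2)cc1)Oc1cc(OCC=C)cc(OC)c1OCC=C
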